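**Retrosynthetic overview**
1. Feature: on ring A, O1 (on C8a) and the styryl-bearing carbon C7 are meta, and C4a, which holds O4, is para to C7. With OH in place of the styryl group, ring A is a resorcinol monoether whose free para C-H is C4a.
2. Late stage: the six aryl pivalates are cleaved last. The C7-vinyl bond to ring B comes from a Heck coupling of the C7 triflate with 3,5-bis(pivaloyloxy)styrene.
3. Key disconnection O4-C4a: the dioxane ring, the only ring made in the route, closes when the C7 phenol is oxidised and the C3 hydroxyl is captured at C4a.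
4. The (2R,3R)-threo precursor comes from the racemic C2-aryloxy C3-ketone by transfer hydrogenation with dynamic kinetic resolution. The ketone comes from resorcinol and the C2-bromo ketone.
5. The bromo ketone comes from the ring C/ring D stilbene (bromohydrin, then oxidation). The stilbene is a Heck product of the same styrene and 4-bromocatechol dipivalate. Rings A to D are bought as arenes.

Key step: step 9

Remark: locants are O1, C2 (ring C), C3 (ring D), O4, C4a, C5 to C8, C8a (ring A), with ring B on the C7 styryl group. Piv = 2,2-dimethylpropanoyl. The given SMILES is read as the (2R,3R)-trans isomer.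
Remark on the chemistry: electron-withdrawing pivalates, not acetal or silyl ethers, protect rings B, C and D. The oxidation in step 9 needs rings C and D to be poor nucleophiles, and it needs the C3 alcohol to resist ionisation. C2 is kept racemic on purpose until step 8.

**Step 1**
Reactants: 1 3,5-dihydroxybenzaldehyde
Product: 2 5-ethenylbenzene-1,3-diol
Conditions: Ph3PCH3Br (3.3 equiv), KOtBu (3.2 equiv), THF, 0 °C to rt; aq NH4Cl
Reagents that add atoms: methyltriphenylphosphonium bromide C[P+](c1ccccc1)(c1ccccc1)c1ccccc1.[Br-]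
Why: Wittig methylenation in which the first two equivalents of ylide only deprotonate the phenols, and the meta phenoxides, not conjugated with the formyl group, leave it electrophilic enough for the remaining ylide.

**Step 2**
Reactants: 2 5-ethenylbenzene-1,3-diol
Product: 3 5-ethenyl-1,3-phenylene bis(2,2-dimethylpropanoate)
Conditions: PivCl, Et3N, DMAP (cat.), CH2Cl2, 0 °C to rt
Reagents that add atoms: pivaloyl chloride CC(C)(C)C(=O)Cl
Why: Nucleophile-catalysed acylation of both phenols gives a hindered ester that should survive carbonate, hot amine base and acid, and that turns the resorcinol ring into a poor nucleophile for step 9.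

**Step 3**
Reactants: 4 4-bromobenzene-1,2-diol
Product: 5 4-bromo-1,2-phenylene bis(2,2-dimethylpropanoate)
Conditions: PivCl, Et3N, DMAP (cat.), CH2Cl2, 0 °C to rt
Reagents that add atoms: pivaloyl chloride CC(C)(C)C(=O)Cl
Why: The same acylation protects the air-sensitive catechol and leaves the C-Br bond free for oxidative addition.

**Step 4**
Reactants: 3 5-ethenyl-1,3-phenylene bis(2,2-dimethylpropanoate); 5 4-bromo-1,2-phenylene bis(2,2-dimethylpropanoate)
Product: 6 (E)-3,3',4,5'-tetrakis(pivaloyloxy)stilbene (ring C-CH=CH-ring D)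
Conditions: Pd(OAc)2 (3 mol %), P(o-tol)3, Et3N, DMF, 100 °C
Reagents that add atoms: none
Why: Mizoroki-Heck reaction in which syn carbopalladation at the terminal styrene carbon and syn beta-hydride elimination give the (E)-alkene, while aryl pivalates are inert to this catalyst and to Et3N.

**Step 5**
Reactants: 6 (E)-3,3',4,5'-tetrakis(pivaloyloxy)stilbene
Product: 7 rac-erythro-2-bromo-2-[3,5-bis(pivaloyloxy)phenyl]-1-[3,4-bis(pivaloyloxy)phenyl]ethanol (OH on C3, Br on C2)
Conditions: NBS, acetone/H2O, rt, dark
Reagents that add atoms: N-bromosuccinimide O=C1CCC(=O)N1Br; water O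
Why: In this bromohydrin formation water should open the bromonium ion at C3, because only ring D has an oxygen para to the benzylic carbon to share the charge whereas ring C has two meta acyloxy groups, and the anti addition gives an erythro racemate whose configuration is erased or reset later.

**Step 6**
Reactants: 7 rac-erythro bromohydrin
Product: 8 rac-2-bromo-2-[3,5-bis(pivaloyloxy)phenyl]-1-[3,4-bis(pivaloyloxy)phenyl]ethanone
Conditions: Dess-Martin periodinane, CH2Cl2, 0 °C to rt
Reagents that add atoms: none
Why: Dess-Martin oxidation of the secondary benzylic alcohol runs without base, so the bromohydrin cannot close to the epoxide.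

**Step 7**
Reactants: 8 rac-bromo ketone; 9 resorcinol
Product: 10 rac-2-(3-hydroxyphenoxy)-2-[3,5-bis(pivaloyloxy)phenyl]-1-[3,4-bis(pivaloyloxy)phenyl]ethanone
Conditions: 9 (5 equiv), K2CO3 (1.5 equiv), acetone, N2, 0 °C to rt
Reagents that add atoms: none
Why: In this Williamson-type SN2 displacement of a benzylic, alpha-keto bromide by resorcinol monoanion, the large excess of the symmetrical diphenol makes a protecting group on ring A unnecessary and the hindered pivalates resist acyl transfer to phenoxide.

**Step 8**
Reactants: 10 rac-aryloxy ketone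
Product: 11 (1R,2R)-2-(3-hydroxyphenoxy)-2-[3,5-bis(pivaloyloxy)phenyl]-1-[3,4-bis(pivaloyloxy)phenyl]ethanol, the (2R,3R)-threo alcohol
Conditions: RuCl[(S,S)-TsDPEN](p-cymene) (2 mol %), HCO2H/Et3N (1:1), DMF, 40 °C
Reagents that add atoms: none
Why: This is a Noyori-Ikariya transfer hydrogenation run as a dynamic kinetic resolution, as in the conversion of racemic benzoins into threo-hydrobenzoins: C2-H lies between a ketone, an aryl ring and an aryloxy group, so Et3N should racemise 10 faster than it is reduced; the (S,S)-catalyst sets (3R) by its recognition of the aryl ketone; and the C2 epimer that places C2-O1 anti to the incoming hydride (polar Felkin-Anh, no chelation in an outer-sphere transfer) reacts faster and sets (2R).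

**Step 9**
Reactants: 11 (2R,3R)-threo alcohol
Product: 14 (2R,3R)-2-[3,5-bis(pivaloyloxy)phenyl]-3-[3,4-bis(pivaloyloxy)phenyl]-2,3-dihydro-1,4-benzodioxin-7-ol, via 4aH-dienone 12 (not isolated), via C4a-acetoxy dienone 13 (not isolated)
Conditions: PhI(OAc)2 (2.1 equiv, portionwise), (CF3)2CHOH (0.02 M), 4 Å MS, 0 °C; then Zn dust, 0 °C to rt
Reagents that add atoms: none
Why: Proposed new method: the C7 phenol exchanges for acetate at the trivalent iodine of PhI(OAc)2, heterolysis of the O-I bond in the ionising, barely nucleophilic solvent leaves an electron-deficient ring A with its largest coefficient at C4a, the C3 hydroxyl tied on through C2 and O1 adds there, and dienone 12 enolises to phenol 14; the closest known reactions are the spirocyclisations of phenols bearing tethered alcohols under PhI(OAc)2 and the para-alkoxylation that leads from phenols to quinone monoketals. The new ring is six-membered and closes on an sp2 carbon of ring A, a 6-exo-trig process if C4a=C5 is counted as the bond that gives way and 6-endo-trig if C4a=C8a is, both allowed, and the threo substrate reaches it in a chair that keeps rings C and D equatorial. No stereocentre is created: the C2-O1 and C3-O bonds stay intact, and the acyloxy groups on ring D stop the C3 alcohol from ionising in this solvent, so (2R,3R) passes unchanged into the trans-dioxane. Because 14 is a para-alkoxyphenol it is oxidised faster than 11 and the reaction cannot be held there by rationing the oxidant, so two equivalents are used on purpose: all material is driven on to the C4a acetoxy ketal 13, which has no phenol left to oxidise, and zinc then removes the acetate, a far better leaving group than the O4 alkoxide, as in the reduction of quinol acetates and quinone monoketals, and gives back 14. The step needs site selectivity between C4a and C8, which the hydroxyl also reaches through a six-membered ring, and this rests on the para preference of oxidised phenols and on the crowding of C8 between O1 and the C7 oxygen. It also needs the oxygen nucleophile to beat carbon ones, since an ortho carbon of ring C could reach C4a through a six-membered ring as well, and the four pivalates secure this by making rings C and D poor nucleophiles and poor electron donors.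

**Step 10**
Reactants: 14 benzodioxin-7-ol
Product: 15 (2R,3R)-2-[3,5-bis(pivaloyloxy)phenyl]-3-[3,4-bis(pivaloyloxy)phenyl]-2,3-dihydro-1,4-benzodioxin-7-yl trifluoromethanesulfonate
Conditions: Tf2O, pyridine, CH2Cl2, 0 °C
Reagents that add atoms: trifluoromethanesulfonic anhydride O=S(=O)(OS(=O)(=O)C(F)(F)F)C(F)(F)F
Why: Sulfonylation of the only free hydroxyl group turns the oxygen that activated ring A into the leaving group for the C7-C bond.

**Step 11**
Reactants: 15 C7 triflate; 3 5-ethenyl-1,3-phenylene bis(2,2-dimethylpropanoate)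
Product: 16 maackin hexapivalate, (E)-alkene, (2R,3R)
Conditions: Pd(OAc)2 (5 mol %), PPh3, LiCl, Et3N, DMF, 90 °C
Reagents that add atoms: none
Why: In this Mizoroki-Heck reaction of an aryl triflate, chloride converts the cationic arylpalladium triflate into the neutral arylpalladium chloride, so insertion should take place at the terminal styrene carbon and give the (E)-stilbene, and neither benzylic ether centre is acidic enough to be touched by Et3N.

**Step 12**
Reactants: 16 maackin hexapivalate
Product: 17 maackin
Conditions: LiAlH4 (excess), THF, 0 °C, Ar; then cold 1 M HCl, EtOAc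
Reagents that add atoms: none
Why: Hydride cleavage of the six aryl esters in an aprotic medium avoids both prolonged acid and alkoxide in alcohol, either of which could open C3-O4 through a ring D para-quinone methide, and C2 cannot ionise because the ring C oxygens are meta, while trans is the more stable arrangement at C3.

**Compound list**
1 | 3,5-dihydroxybenzaldehyde | O=Cc1cc(O)cc(O)c1 | starting material
2 | 5-ethenylbenzene-1,3-diol | C=Cc1cc(O)cc(O)c1 | intermediate
3 | 5-ethenyl-1,3-phenylene bis(2,2-dimethylpropanoate) | C=Cc1cc(OC(=O)C(C)(C)C)cc(OC(=O)C(C)(C)C)c1 | intermediate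
4 | 4-bromobenzene-1,2-diol | Oc1ccc(Br)cc1O | starting material
5 | 4-bromo-1,2-phenylene bis(2,2-dimethylpropanoate) | CC(C)(C)C(=O)Oc1ccc(Br)cc1OC(=O)C(C)(C)C | intermediate
6 | (E)-3,3',4,5'-tetrakis(pivaloyloxy)stilbene | CC(C)(C)C(=O)Oc1ccc(/C=C/c2cc(OC(=O)C(C)(C)C)cc(OC(=O)C(C)(C)C)c2)cc1OC(=O)C(C)(C)C | intermediate
7 | rac-erythro bromohydrin (racemate, one enantiomer drawn) | O[C@H](c1ccc(OC(=O)C(C)(C)C)c(OC(=O)C(C)(C)C)c1)[C@@H](Br)c1cc(OC(=O)C(C)(C)C)cc(OC(=O)C(C)(C)C)c1 | intermediate
8 | rac-C2-bromo C3-ketone | O=C(c1ccc(OC(=O)C(C)(C)C)c(OC(=O)C(C)(C)C)c1)C(Br)c1cc(OC(=O)C(C)(C)C)cc(OC(=O)C(C)(C)C)c1 | intermediate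
9 | resorcinol | Oc1cccc(O)c1 | starting material
10 | rac-C2-(3-hydroxyphenoxy) C3-ketone | O=C(c1ccc(OC(=O)C(C)(C)C)c(OC(=O)C(C)(C)C)c1)C(Oc1cccc(O)c1)c1cc(OC(=O)C(C)(C)C)cc(OC(=O)C(C)(C)C)c1 | intermediate
11 | (2R,3R)-threo alcohol, key-step precursor | Oc1cccc(c1)O[C@H](c1cc(OC(=O)C(C)(C)C)cc(OC(=O)C(C)(C)C)c1)[C@@H](c1ccc(OC(=O)C(C)(C)C)c(OC(=O)C(C)(C)C)c1)O | intermediate
12 | 4aH-dienone (C4a configuration undefined) | O=C1C=CC2C(=C1)O[C@H](c1cc(OC(=O)C(C)(C)C)cc(OC(=O)C(C)(C)C)c1)[C@@H](c1ccc(OC(=O)C(C)(C)C)c(OC(=O)C(C)(C)C)c1)O2 | intermediate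
13 | C4a-acetoxy dienone (C4a configuration undefined) | O=C1C=CC2(OC(C)=O)C(=C1)O[C@H](c1cc(OC(=O)C(C)(C)C)cc(OC(=O)C(C)(C)C)c1)[C@@H](c1ccc(OC(=O)C(C)(C)C)c(OC(=O)C(C)(C)C)c1)O2 | intermediate
14 | (2R,3R)-2,3-diaryl-2,3-dihydro-1,4-benzodioxin-7-ol, key-step product | Oc1ccc2c(c1)O[C@H](c1cc(OC(=O)C(C)(C)C)cc(OC(=O)C(C)(C)C)c1)[C@@H](c1ccc(OC(=O)C(C)(C)C)c(OC(=O)C(C)(C)C)c1)O2 | intermediate
15 | C7 triflate | O=S(=O)(Oc1ccc2c(c1)O[C@H](c1cc(OC(=O)C(C)(C)C)cc(OC(=O)C(C)(C)C)c1)[C@@H](c1ccc(OC(=O)C(C)(C)C)c(OC(=O)C(C)(C)C)c1)O2)C(F)(F)F | intermediate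
16 | maackin hexapivalate | CC(C)(C)C(=O)Oc1cc(OC(=O)C(C)(C)C)cc(/C=C/c2ccc3c(c2)O[C@H](c2cc(OC(=O)C(C)(C)C)cc(OC(=O)C(C)(C)C)c2)[C@@H](c2ccc(OC(=O)C(C)(C)C)c(OC(=O)C(C)(C)C)c2)O3)c1 | intermediate
17 | maackin | Oc1cc(O)cc(/C=C/c2ccc3c(c2)O[C@H](c2cc(O)cc(O)c2)[C@@H](c2ccc(O)c(O)c2)O3)c1 | target

**Totals**
Total step count: 12.
Longest linear sequence: 11 steps (1, 2, 4, 5, 6, 7, 8, 9, 10, 11, 12).

**Steps most likely to fail**

Step 9.
- What may go wrong: the hindered secondary alcohol may arrive too late, so that acetate, solvent or a second phenol captures the oxidised ring. Closure may go to C8. The over-oxidised stage may decay by hydrolytic opening of the ketal before zinc is added.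
- Fallback (known chemistry): it sets out from 11 and returns at 14, making O4-C4a by cross-coupling instead of oxidation.
  - NBS in MeCN at low temperature brominates ring A para to the free hydroxyl and should give the 2-bromo-5-hydroxyphenyl ether F1.
  - TIPSCl and imidazole silylate only the phenol, giving the silyl ether F2.
  - Intramolecular Buchwald-Hartwig etherification follows (Pd(OAc)2, 2-(di-tert-butylphosphino)-1,1'-binaphthyl, Cs2CO3, toluene, 70 °C). It closes the ring with retention at C3 to the 7-silyloxy benzodioxane F3.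
  - Bu4NF buffered with AcOH frees 14.

Step 8.
- What may go wrong: the C2 epimer that reacts faster may be the one leading to the erythro series, with ring C rather than O1 standing anti to the hydride.
- Fallback: it sets out from 10 and returns at 11, setting C3 by inversion.
  - RuCl[(R,R)-TsDPEN](p-cymene) under the same conditions would then give the (2R,3S)-erythro alcohol F4.
  - Mitsunobu reaction with chloroacetic acid, PPh3 and DIAD inverts C3 to the (2R,3R)-chloroacetate F5. The deactivated ring D favours a clean SN2 course, and the strong acid outcompetes the ring A phenol.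
  - Thiourea and NaHCO3 in EtOH remove the chloroacetyl group without touching the aryl pivalates.

Step 11.
- What may go wrong: oxidative addition of the electron-rich triflate may be sluggish, S-O cleavage may return the phenol, or insertion may occur at the internal alkene carbon through a cationic palladium species.
- Fallback: it sets out from 3 and 15 and returns at 16, fixing the alkene geometry before the coupling.
  - Cross-metathesis of 3 with vinylboronic acid pinacol ester (second-generation Grubbs catalyst, CH2Cl2, 40 °C) should give the (E)-styrylboronate F6.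
  - Suzuki-Miyaura coupling of F6 with 15 (PdCl2(dppf), CsF, 1,4-dioxane, 80 °C) forms the C7-vinyl bond with retention of geometry.

**Further compounds**
F1 | step 9 | (1R,2R)-2-(2-bromo-5-hydroxyphenoxy)-2-[3,5-bis(pivaloyloxy)phenyl]-1-[3,4-bis(pivaloyloxy)phenyl]ethanol | Oc1ccc(Br)c(c1)O[C@H](c1cc(OC(=O)C(C)(C)C)cc(OC(=O)C(C)(C)C)c1)[C@@H](c1ccc(OC(=O)C(C)(C)C)c(OC(=O)C(C)(C)C)c1)O
F2 | step 9 | triisopropylsilyl ether of F1 at the ring A phenol | CC(C)[Si](C(C)C)(C(C)C)Oc1ccc(Br)c(c1)O[C@H](c1cc(OC(=O)C(C)(C)C)cc(OC(=O)C(C)(C)C)c1)[C@@H](c1ccc(OC(=O)C(C)(C)C)c(OC(=O)C(C)(C)C)c1)O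
F3 | step 9 | (2R,3R)-7-(triisopropylsilyloxy)-2,3-diaryl-2,3-dihydro-1,4-benzodioxine | CC(C)[Si](C(C)C)(C(C)C)Oc1ccc2c(c1)O[C@H](c1cc(OC(=O)C(C)(C)C)cc(OC(=O)C(C)(C)C)c1)[C@@H](c1ccc(OC(=O)C(C)(C)C)c(OC(=O)C(C)(C)C)c1)O2
F4 | step 8 | (2R,3S)-erythro alcohol | Oc1cccc(c1)O[C@H](c1cc(OC(=O)C(C)(C)C)cc(OC(=O)C(C)(C)C)c1)[C@H](c1ccc(OC(=O)C(C)(C)C)c(OC(=O)C(C)(C)C)c1)O
F5 | step 8 | (2R,3R)-C3 chloroacetate | Oc1cccc(c1)O[C@H](c1cc(OC(=O)C(C)(C)C)cc(OC(=O)C(C)(C)C)c1)[C@@H](c1ccc(OC(=O)C(C)(C)C)c(OC(=O)C(C)(C)C)c1)OC(=O)CCl
F6 | step 11 | (E)-2-[3,5-bis(pivaloyloxy)phenyl]ethenylboronic acid pinacol ester | CC(C)(C)C(=O)Oc1cc(/C=C/B2OC(C)(C)C(C)(C)O2)cc(OC(=O)C(C)(C)C)c1
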